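## Structural features

The target (14) is an achiral, centrosymmetric bis(indolyl)quinone. Its core is a fully substituted 1,4-benzoquinone ring (ring atoms C1 to C6) with carbonyls at C1 and C4, methoxy groups at C2 and C5, and identical 2-(2-methylbut-3-en-2-yl)-1H-indol-3-yl groups at C3 and C6. There is no stereocentre; the only stereochemical feature is hindered rotation about the two indole C3–quinone bonds, which needs no control. Each of these bonds joins a quinone carbon flanked by C=O and C–OMe to an indole C3 flanked by C3a and by a C2 that carries a quaternary carbon, so each is a tetra-ortho-substituted biaryl-type bond. The fragile groups are the 2-methylbut-3-en-2-yl groups (acid-labile, with terminal vinyl groups open to hydrogenation, hydrometalation and Heck chemistry), the free N–H indoles (oxidants, electrophiles) and the methoxyquinone (a redox-active vinylogous ester that nucleophiles attack). The real difficulty is to make two very congested aryl–ring bonds on a hexasubstituted ring at the quinone oxidation level without exposing the 2-methylbut-3-en-2-yl groups to acid or oxidant. The key step exploits the fact that the ring is the bis(methyl enol ether) of a cyclohexane-1,2,4,5-tetraone whose six carbons are two identical triads, C3–C2–C1 and C6–C5–C4, joined head to tail; each triad with its indole is an indol-3-ylpyruvate. Bonds C1–C6 and C3–C4 can therefore be made by two Claisen acylations of one monomer, the hindered aryl–ring bonds are carried in as ordinary indole C3–CH2 bonds, and the quinone oxidation level comes from the carboxyl carbons.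

## Logic of the disconnections

14 to 13: the two O–CH3 bonds at the C2 and C5 oxygens are cut. The free bis-enol is what a condensation-based ring synthesis delivers, and its two hydroxyls are far more acidic than any other X–H in the molecule. The gain is small but it places the only alkylation at the very end. The forward step must methylate the two enol oxygens only, not the indole nitrogens and not the carbonyl oxygens.

13 to two molecules of 11 (through 12): the ring bonds C3–C4 and C6–C1 are cut. Each ring carbonyl carbon is seen as a former ester carbon, and each indolyl-bearing ring carbon as a former enolisable methylene. This removes the whole central ring, halves the molecule, and turns both hindered aryl–ring bonds into indole C3–CH2 bonds of a three-carbon side chain. The forward step must favour C-acylation at the ester over aldol addition at the ketone, twice, the second time intramolecularly.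

11 to 10: the ketone C=O is traced back to C=N–OH. The keto ester 11 is enolisable and air-sensitive, so it is best unmasked just before use, and the oxime is what the C3-alkylation gives directly. The forward step must cleave the C=N bond without touching the vinyl groups or reducing the new ketone.

10 to 6 and 8 (through 9): the indole C3–CH2 bond is cut. The electrophilic carbon is primary and unhindered, so the 2-tert-alkyl group on 6 matters little, and the complete pyruvate chain arrives in one operation. The forward step needs C3- over N-alkylation and an electrophile reactive enough for a hindered indole.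

8 to 7: the C=N bond is cut, leading back to a commercial bromo keto ester. The forward step must condense at the ketone without displacing bromide.

6 to 2 and 3 (through 4 and 5): the indole bonds C2–C3 and N1–C2 are cut. The quaternary carbon and its vinyl group then come intact from a non-enolisable ester, and the ring is closed under strongly basic, acid-free conditions that the 2-methylbut-3-en-2-yl group tolerates. The forward step needs clean C-acylation of a benzylic anion by a hindered ester.

2 to 1: the N–Si bond is cut, leading to a commercial aniline. The forward step must stop at monosilylation.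

## Other disconnections considered

Alternative 1: the first plan that comes to mind cuts both indole C3–quinone bonds. In the forward direction 6 adds twice, with re-oxidation, to a tetrahalo-1,4-benzoquinone to give the dibromide A1, and halide-to-methoxide exchange then gives 14. Each new C–C bond is made intermolecularly at its most hindered point, the second one next to a carbon already carrying a 2-tert-alkylindole. The additions need acid or base promotion and a stoichiometric quinone oxidant in the presence of the acid-sensitive 2-methylbut-3-en-2-yl groups, and the methoxy pattern still has to be set by a separate exchange. The chosen plan never forms these bonds in a congested setting and needs no oxidant.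

Alternative 2: a two-directional indole annulation cuts N1–C2 and C3–C3a of both indoles. In the forward direction a double Larock heteroannulation (Pd(OAc)2 catalysis) of a 2-haloaniline with the bis-alkyne A2 gives the bis-indole A3, and oxidative demethylation with (NH4)2Ce(NO3)6 gives 14. Each alkyne of A2 lies between a quaternary carbon and an arene with two ortho methoxy groups, so carbopalladation is sterically doubtful at both termini. The vinyl groups offer a competing Heck pathway, and the final oxidation with tetravalent cerium must spare two electron-rich N–H indoles. A2 itself needs several steps, so the plan is longer and its end-game less secure than a redox-neutral ring synthesis.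

Alternative 3: a two-directional late-stage reverse prenylation cuts both indole C2–C(CH3)2 bonds. In the forward direction the bis-indole A4 is chlorinated at both indole C3 atoms and treated with a prenyl-dialkylborane, which transfers the allyl group with transposition to C2 to give A3, followed by oxidation to 14. The chlorination must choose the indole C3 positions over a very electron-rich tetramethoxybenzene ring. Two quaternary carbons must be built ortho to existing congested aryl–aryl bonds, and A4 still requires the conventional aryl–ring coupling and an oxidative end-game. The chosen plan installs the quaternary carbon on a simple benzylic anion before any congestion exists.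

Key step: step 6

Assumption 1: methyl 2,2-dimethylbut-3-enoate (3) and ethyl bromopyruvate (7) are taken as commercial; the parent acid of 3 is a catalogue compound.
Assumption 2: the oximes 8 and 10 are drawn with the hydroxyl anti to the ester; the geometry is of no consequence because 8 reacts through 9 and the C=N bond of 10 is cleaved in step 5.

## Route

Step 1
Reactants: 1 2-methylaniline
Product: 2 2-methyl-N-(trimethylsilyl)aniline
Conditions: n-BuLi (1.05 equiv), THF, −78 to 0 °C; then Me3SiCl, 0 °C to rt; distillation
Reagents that add atoms: chlorotrimethylsilane, C[Si](C)(C)Cl
Why: N-lithiation of the aniline followed by N-silylation of the lithium anilide; 1:1 stoichiometry should stop at the monosilyl amine needed for the Peterson-type closure in step 2.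

Step 2
Reactants: 2 2-methyl-N-(trimethylsilyl)aniline; 3 methyl 2,2-dimethylbut-3-enoate
Product: 6 2-(2-methylbut-3-en-2-yl)-1H-indole, via dilithiated silylaniline 4 (not isolated), via lithiated silylamino ketone 5 (not isolated)
Conditions: n-BuLi (2.2 equiv), hexane, reflux; then 3, THF, −78 °C to rt; H2O
Reagents that add atoms: none
Why: Smith modification of the Madelung indole synthesis: the N,C-dilithio species 4 C-acylates the non-enolisable ester 3 to ketone 5, whose N-silyl lithium amide adds to the carbonyl and eliminates lithium trimethylsilanolate (aza-Peterson olefination) to a 3H-indole that tautomerises to 6. The acid-free conditions leave the 2-methylbut-3-en-2-yl group intact, and the isolated vinyl group is inert to the benzylic organolithium at low temperature.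

Step 3
Reactants: 7 ethyl 3-bromo-2-oxopropanoate
Product: 8 ethyl (2Z)-3-bromo-2-(hydroxyimino)propanoate
Conditions: NH2OH·HCl, CHCl3/MeOH 1:1, rt
Reagents that add atoms: hydroxylamine hydrochloride, NO.Cl
Why: Oxime formation by condensation at the ketone carbonyl, which is far more electrophilic than the ester; the mild, base-free conditions should avoid displacement of the bromide.

Step 4
Reactants: 6 2-(2-methylbut-3-en-2-yl)-1H-indole; 8 ethyl (2Z)-3-bromo-2-(hydroxyimino)propanoate
Product: 10 ethyl (2E)-2-(hydroxyimino)-3-[2-(2-methylbut-3-en-2-yl)-1H-indol-3-yl]propanoate, via ethyl 2-nitrosoprop-2-enoate 9 (not isolated)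
Conditions: Na2CO3, CH2Cl2, rt, slow addition of 8
Reagents that add atoms: none
Why: Gilchrist-type nitrosoalkene alkylation of an indole: Na2CO3 effects 1,4-elimination of HBr from 8 to the transient nitrosoalkene 9, whose unhindered CH2 terminus is attacked by the nucleophilic C3 of 6 (conjugate addition, or hetero-Diels–Alder addition across C2–C3 followed by ring opening and rearomatisation). C3 is the only open nucleophilic carbon and the electrophilic carbon is primary, so the 2-tert-alkyl group should not block the reaction.

Step 5
Reactants: 10 ethyl (2E)-2-(hydroxyimino)-3-[2-(2-methylbut-3-en-2-yl)-1H-indol-3-yl]propanoate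
Product: 11 ethyl 3-[2-(2-methylbut-3-en-2-yl)-1H-indol-3-yl]-2-oxopropanoate
Conditions: TiCl3 (aq), NH4OAc, THF/H2O, rt, argon; product used at once
Reagents that add atoms: water, O
Why: Reductive deoximation: trivalent titanium cleaves the N–O bond to the N–H imine (in equilibrium with its enamine), which is hydrolysed in the buffered aqueous medium to the α-keto ester. The isolated alkene, the ester and the indole are inert to aqueous TiCl3 at near-neutral pH.

Step 6
Reactants: 11 ethyl 3-[2-(2-methylbut-3-en-2-yl)-1H-indol-3-yl]-2-oxopropanoate (two molecules)
Product: 13 2,5-dihydroxy-3,6-bis[2-(2-methylbut-3-en-2-yl)-1H-indol-3-yl]cyclohexa-2,5-diene-1,4-dione, via acyclic triketo ester 12 (not isolated)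
Conditions: NaOEt (2.5 equiv), EtOH, 0 °C to reflux, argon; then 1 M HCl, 0 °C
Reagents that add atoms: none
Why: Proposed new method: in ethoxide the enolate of 11, nucleophilic at its indolylmethine carbon, should acylate the oxalyl-type ester carbonyl of a second molecule of 11 to give the 1,3-diketone 12, which is held as its stabilised enolate. A second deprotonation at the remaining indolylmethylene of 12 then lets that carbon attack the surviving ester carbonyl, and loss of ethoxide gives the cyclohexane-1,2,4,5-tetraone, whose bis-enol is 13 and which is drained irreversibly as a doubly vinylogous carboxylate dianion. The closest known reaction types are the Claisen condensation of benzylic ketones with oxalic esters and the Dieckmann cyclisation, and the pairing of two arylpyruvate units in this sense is the way the natural quinones of this family are assembled from thioester-activated indolylpyruvate. The one ring closed is the central six-membered carbocycle (bonds C1–C6 and C3–C4), the second bond by a 6-exo-trig acyl substitution. No stereocentre is formed, and head-to-tail pairing is the only way two molecules of 11 can close a six-membered ring, so no regiochemical choice exists. The selectivity needed is C-acylation at the ester over aldol addition to the ketone and over O-acylation: aldolates and enol lactones form reversibly in hot ethoxide, the aldol path must build a fully substituted sp3 carbon next to the methine that carries the bulky 2-tert-alkylindole, whereas the Claisen path keeps every ring carbon sp2 and alone ends in the dianion sink. The quinone oxidation level comes from the two carboxyl carbons, so no oxidant or acid touches the indoles or the 2-methylbut-3-en-2-yl groups.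

Step 7
Reactants: 13 2,5-dihydroxy-3,6-bis[2-(2-methylbut-3-en-2-yl)-1H-indol-3-yl]cyclohexa-2,5-diene-1,4-dione
Product: 14 2,5-dimethoxy-3,6-bis[2-(2-methylbut-3-en-2-yl)-1H-indol-3-yl]cyclohexa-2,5-diene-1,4-dione
Conditions: Me3SiCHN2 (excess), toluene/MeOH 4:1, 0 °C to rt
Reagents that add atoms: (trimethylsilyl)diazomethane, C[Si](C)(C)C=[N+]=[N-]
Why: Diazoalkane O-methylation of the two strongly acidic vinylogous carboxylic acid hydroxyls, with methanol releasing the methylating species from the silyl reagent. The indole N–H groups are far too weakly acidic to protonate the reagent, and the para-quinone diether is the favoured tautomeric series.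

## Compound list

1 | 2-methylaniline | Cc1ccccc1N | starting material
2 | 2-methyl-N-(trimethylsilyl)aniline | Cc1ccccc1N[Si](C)(C)C | intermediate
3 | methyl 2,2-dimethylbut-3-enoate | C=CC(C)(C)C(=O)OC | starting material
4 | lithium [2-(lithiomethyl)phenyl](trimethylsilyl)azanide | [Li]Cc1ccccc1N([Li])[Si](C)(C)C | intermediate
5 | lithium [2-(3,3-dimethyl-2-oxopent-4-en-1-yl)phenyl](trimethylsilyl)azanide | C=CC(C)(C)C(=O)Cc1ccccc1N([Li])[Si](C)(C)C | intermediate
6 | 2-(2-methylbut-3-en-2-yl)-1H-indole | C=CC(C)(C)c1cc2ccccc2[nH]1 | intermediate
7 | ethyl 3-bromo-2-oxopropanoate | CCOC(=O)C(=O)CBr | starting material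
8 | ethyl (2Z)-3-bromo-2-(hydroxyimino)propanoate | CCOC(=O)/C(CBr)=N/O | intermediate
9 | ethyl 2-nitrosoprop-2-enoate | C=C(N=O)C(=O)OCC | intermediate
10 | ethyl (2E)-2-(hydroxyimino)-3-[2-(2-methylbut-3-en-2-yl)-1H-indol-3-yl]propanoate | CCOC(=O)/C(Cc1c(C(C)(C)C=C)[nH]c2ccccc12)=N/O | intermediate
11 | ethyl 3-[2-(2-methylbut-3-en-2-yl)-1H-indol-3-yl]-2-oxopropanoate | CCOC(=O)C(=O)Cc1c(C(C)(C)C=C)[nH]c2ccccc12 | intermediate
12 | ethyl 3,6-bis[2-(2-methylbut-3-en-2-yl)-1H-indol-3-yl]-2,4,5-trioxohexanoate (racemic at C3, enolised in the flask) | CCOC(=O)C(=O)C(c1c(C(C)(C)C=C)[nH]c2ccccc12)C(=O)C(=O)Cc1c(C(C)(C)C=C)[nH]c2ccccc12 | intermediate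
13 | 2,5-dihydroxy-3,6-bis[2-(2-methylbut-3-en-2-yl)-1H-indol-3-yl]cyclohexa-2,5-diene-1,4-dione | C=CC(C)(C)c1[nH]c2ccccc2c1C1=C(O)C(=O)C(c2c(C(C)(C)C=C)[nH]c3ccccc23)=C(O)C1=O | intermediate
14 | 2,5-dimethoxy-3,6-bis[2-(2-methylbut-3-en-2-yl)-1H-indol-3-yl]cyclohexa-2,5-diene-1,4-dione | C=CC(C)(C)c1[nH]c2ccccc2c1C1=C(OC)C(=O)C(c2c(C(C)(C)C=C)[nH]c3ccccc23)=C(OC)C1=O | target

## Step count and risks

Total step count: 7. Longest linear sequence: 6 (steps 1, 2, 4, 5, 6, 7).

Step 6 (key step, proposed new method). The most likely failure is diversion of the enolate into aldol addition at the ketone carbonyl of a second molecule, followed by lactonisation, faster than C-acylation at the ester. The sequence may also stall after the first acylation, because the second enolisation must occur at a very hindered methylene. The fallback uses known chemistry, sets out from 6 and returns at 13. Acid-promoted conjugate addition of 6 to 2,5-dichloro-1,4-benzoquinone (HCl, THF), with re-oxidation by DDQ, should give the mono-adduct 2,5-dichloro-3-[2-(2-methylbut-3-en-2-yl)-1H-indol-3-yl]cyclohexa-2,5-diene-1,4-dione F1. A second addition of 6 (AcOH, then DDQ) should give 2,5-dichloro-3,6-bis[2-(2-methylbut-3-en-2-yl)-1H-indol-3-yl]cyclohexa-2,5-diene-1,4-dione F2. Hydrolysis of both vinylogous acid chlorides with NaOH in aqueous MeOH at reflux, then acidification, gives 13.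

Step 2. C-Acylation of the benzylic anion by the α,α-disubstituted ester may be slow, and proton transfer from the product ketone may quench the dianion, so that ring closure remains incomplete. The fallback reverses the order of bond formation, sets out from 1 and 3 and returns at 6. AlMe3-mediated aminolysis of 3 by 1 (toluene, heat) gives 2,2-dimethyl-N-(2-methylphenyl)but-3-enamide F3. A Madelung cyclisation under n-BuLi in THF at 0 °C to rt then closes C2–C3 by attack of the benzylic anion on the amide carbonyl and gives 6.

Step 4. The nitrosoalkene may oligomerise, or react at nitrogen, faster than the shielded C3 of the indole adds to it. The fallback changes the electrophile and the bond-forming mode, sets out from 6 and returns at 11. A Mannich reaction of 6 with dimethylmethylideneammonium iodide gives N,N-dimethyl-1-[2-(2-methylbut-3-en-2-yl)-1H-indol-3-yl]methanamine F4. Thermal elimination–addition alkylation of ethyl nitroacetate with F4 (xylene, reflux) gives ethyl 3-[2-(2-methylbut-3-en-2-yl)-1H-indol-3-yl]-2-nitropropanoate F5. A reductive Nef reaction (aqueous TiCl3, NH4OAc) converts F5 into 11.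

Step 5. Over-reduction of the intermediate imine, or of the new α-keto ester, by trivalent titanium may compete with hydrolysis, and the enolisable product may self-condense or autoxidise during aqueous work-up. The fallback replaces reductive hydrolysis by full reduction and oxidative transamination, sets out from 10 and returns at 11. Reduction with Zn in AcOH gives ethyl 2-amino-3-[2-(2-methylbut-3-en-2-yl)-1H-indol-3-yl]propanoate F6. Condensation of F6 with 3,5-di-tert-butyl-1,2-benzoquinone in MeOH, prototropic shift and mild hydrolysis with aqueous oxalic acid release 11.

Step 7. Alkylation may stop at the monoether, or occur at a carbonyl oxygen to give an ortho-quinone ether, and the diazoalkane may add to the quinone. The fallback replaces O-alkylation by a thermodynamically controlled addition–elimination, sets out from 13 and returns at 14: acid-catalysed vinylogous esterification with MeOH and HC(OMe)3 and catalytic p-toluenesulfonic acid at rt. It makes no new compound.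

## Further compounds

F1 | step 6 | 2,5-dichloro-3-[2-(2-methylbut-3-en-2-yl)-1H-indol-3-yl]cyclohexa-2,5-diene-1,4-dione | C=CC(C)(C)c1[nH]c2ccccc2c1C1=C(Cl)C(=O)C=C(Cl)C1=O
F2 | step 6 | 2,5-dichloro-3,6-bis[2-(2-methylbut-3-en-2-yl)-1H-indol-3-yl]cyclohexa-2,5-diene-1,4-dione | C=CC(C)(C)c1[nH]c2ccccc2c1C1=C(Cl)C(=O)C(c2c(C(C)(C)C=C)[nH]c3ccccc23)=C(Cl)C1=O
F3 | step 2 | 2,2-dimethyl-N-(2-methylphenyl)but-3-enamide | C=CC(C)(C)C(=O)Nc1ccccc1C
F4 | step 4 | N,N-dimethyl-1-[2-(2-methylbut-3-en-2-yl)-1H-indol-3-yl]methanamine | C=CC(C)(C)c1[nH]c2ccccc2c1CN(C)C
F5 | step 4 | ethyl 3-[2-(2-methylbut-3-en-2-yl)-1H-indol-3-yl]-2-nitropropanoate (racemic) | CCOC(=O)C(Cc1c(C(C)(C)C=C)[nH]c2ccccc12)[N+](=O)[O-]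
F6 | step 5 | ethyl 2-amino-3-[2-(2-methylbut-3-en-2-yl)-1H-indol-3-yl]propanoate (racemic) | CCOC(=O)C(N)Cc1c(C(C)(C)C=C)[nH]c2ccccc12
F0 | step 7 | none | none
A1 | alternative 1 | 2,5-dibromo-3,6-bis[2-(2-methylbut-3-en-2-yl)-1H-indol-3-yl]cyclohexa-2,5-diene-1,4-dione | C=CC(C)(C)c1[nH]c2ccccc2c1C1=C(Br)C(=O)C(c2c(C(C)(C)C=C)[nH]c3ccccc23)=C(Br)C1=O
A2 | alternative 2 | 1,4-bis(3,3-dimethylpent-4-en-1-yn-1-yl)-2,3,5,6-tetramethoxybenzene | C=CC(C)(C)C#Cc1c(OC)c(OC)c(C#CC(C)(C)C=C)c(OC)c1OC
A3 | alternative 2 | 3,3'-(2,3,5,6-tetramethoxy-1,4-phenylene)bis[2-(2-methylbut-3-en-2-yl)-1H-indole] | C=CC(C)(C)c1[nH]c2ccccc2c1-c1c(OC)c(OC)c(-c2c(C(C)(C)C=C)[nH]c3ccccc23)c(OC)c1OC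
A4 | alternative 3 | 3,3'-(2,3,5,6-tetramethoxy-1,4-phenylene)bis(1H-indole) | COc1c(OC)c(-c2c[nH]c3ccccc23)c(OC)c(OC)c1-c1c[nH]c2ccccc12
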